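The numbers are assumed; the run is a simulation.

Early in Sunday's run X is still forming from G while J already gives L, and each L then either catches an X or meets another L.

| setting | Sunday's | Wednesday's | Thursday's | Tuesday's |
|---|---|---|---|---|
| G | 29 mM | 29 mM | 29 mM | 29 mM |
| J | 37.7 mM | 37.7 mM | 37.7 mM | 37.7 mM (fed, over 6.40 h) |
| time | 8.0 h |  |  | 8.0 h |
| remark | everything together in a closed stirred flask, run for 8.0 h | a single well-mixed tank run continuously and read at steady state, 80.0 h in it on average | a single well-mixed tank run continuously and read at steady state, 8.0 h in it on average | all but J at the start; J goes in evenly over 6.40 h, the run ends at 8.0 h |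

    G ⇌ X (K1 = 1.8, k1 = 2.50 × 10⁻⁴ s⁻¹)
    J → L (k2 = 4.41 × 10⁻⁴ s⁻¹)
    X + L → X.L (k3 = 0.203 M⁻¹ s⁻¹)
    2 L → L2 (k4 = 0.401 M⁻¹ s⁻¹)
    J + X.L ⇌ J.X.L, settled at all times (K5 = 53.4 M⁻¹)

1. the set-up with the highest amount of X at the outlet or at the end, in percent of the G put in ("none" if the first two lie within 2 percentage points) (Sunday's / Wednesday's / Thursday's / Tuesday's / none)
2. amount of X at the outlet or at the end, in percent of the G put in, Sunday's
3. amount of X at the outlet or at the end, in percent of the G put in, Wednesday's
4. amount of X at the outlet or at the end, in percent of the G put in, Thursday's
5. amount of X at the outlet or at the end, in percent of the G put in, Tuesday's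

- amounts and yields of X.L count J.X.L too
- where a step has two of a species, its rate is k times that concentration squared, and two are used at each turn
- the stated concentrations are those of everything mixed, before any reaction; amounts are the same in each set-up
- the feed brings no volume worth counting
- run time (Sunday's): 8.0 h

The bench rule counts equivalents: in Sunday's flask J stands at 1.30 per G, each J gives one L and each L takes one X, so X ought to be used up. The border of that rule is a ratio. In Sunday's flask the half-life of J by step 2, 0.44 h, is close to 0.495 h, the relaxation half-life of G and X, so L arrives while X is still climbing towards its balance share of the pool, 64.3%. Dividing the relaxation rate 1.40 h⁻¹ by the sum of itself and the rate of step 2 removes time: the average L finds 46.9% of the balance X.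

I take L as used as fast as it is made. I then divide the speed at which that X catches an L by the speed at which L is lost to its own kind when J is feeding it, and call this the trap number, a selectivity factor 0.486. It lies below one, and solving the balance of L gives 38.2% of the charged J ending on X, less than half. So I reckon the working equivalents in Sunday's flask at 0.496, not 1.30, and I give X its balance share of the uncaught pool, 32.4% of the G charged.

In Tuesday's flask J enters over 6.40 h, far longer than its half-life, so X has time to rise while L is made slowly; I expect a higher trap number there and less X left than in Sunday's flask.

The forecast names Sunday's as best, with 31%, 6.8%, 15% and 6% in the order asked, holding that “both continuous tanks hold L low and X gets trapped far more”.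

The flasks give 28.1%, 6.82%, 14.9% and 7.78%, and Sunday's is best. In Sunday's flask steps 3 and 4 ran while J gave L, and by 4.00 h step 3 had 96% of its turnover behind it, with J at 0.753% of its charge. At 8.00 h in Sunday's flask X held 28.1% and G 15.6% of the G charged, and the X.L, all its forms counted, came to 43.3% of the J charged against my 38.2%. For the neighbour of Sunday's flask with 73 mM of G, the trap number becomes 1.22, the share of J 68.6%, and X 41.5% of the G charged; that flask gives 41.1%.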